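Follow one molecule.

starting material 0.10 M; partner 0.400 M; protic impurity 0.0500 M; time 3.0 d

    partner → decomposed reagent (k1 = 0.0014 /min)
    starting material + partner → product + by-product (k2 = 0.0082 /M/min)
    starting material + protic impurity → quenched substrate (k3 = 0.037 /M/min)
    2 starting material → homo dimer (k4 = 0.45 /M/min)

- percent here means starting material units held: one homo dimer counts as two
- a step written with two of one species runs at k times the square of its concentration and takes two of it each time
- the reaction counts as stopped when no species that holds the starting material changes by six tenths of a point or more over the second half of the time
- run time (flask): 3.0 d

* why nothing more happens at 3.0 d, or that something still does (it is still moving / all of the starting material has reacted)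
* part of the starting material gone at 3.0 d
* the product standing at 3.0 d, as a percentage of the starting material charged

**The fork.** I take a molecule of starting material in this flask at the moment some fraction of the charge is left, and I ask for its chances. Per minute the partner claims it at 0.00328 /min and the protic impurity at 0.00185 /min, both held at their charges as pseudo-first-order terms, so these side routes make 0.00513 /min. Dimerisation claims it at 0.0900 /min times the fraction left, which gives odds of 17.5 at the full charge.

**The share.** Averaging the molecule's chance of a side route over the fractions, from the full charge down to nothing, gives the logarithm of one plus the odds, divided by the odds. This comes to 16.6%, and I call it the escape share, the part of the charge that avoids dimerisation.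

**The ledger.** For this flask I book 10.6% to product and 6.00% to quenched substrate, split as the two side routes stand, and the remaining 83.4% to homo dimer. I expect the starting material to be gone by 3.0 d, because its half-life on the protic impurity route, 0.26 d at the charged impurity, is short against that time; the coupling half-life of 0.15 d holds at the charged partner, so I don't count on it to clear the last of the starting material. I expect my product entry to be high, because the partner's half-life of 0.34 d is also short against that time.

**The check.** The forecast says all of the starting material has reacted, with 100% gone (range 99.9% to 100%) and product at 9.6% (range 8.5% to 10.5%), lower than my entry, on the ground that “the slow coupling with the partner gets only about a tenth”. This flask gives: all of the starting material has reacted, with >99.9% gone and product at 9.76%.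

**The odds.** At the start of this flask, dimerisation uses starting material 27 times as fast as coupling does, and at 3.0 d homo dimer stands at 84.1% beside product at 9.76%, which is 0.84 percentage points under my entry. In the neighbouring flask with 1.6 M of partner, the side routes make 0.0150 /min, the odds fall to 6.01, the escape share is 32.4%, and my product entry becomes 28.4%, while that flask gives 27.7%.

The constants were drawn at random within sensible limits; what happens was integrated by code.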